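The slowness of the late steps tells us to ask first what the end state must be, and only then how fast it is approached.

    starting material + partner → intermediate + by-product (k1 = 0.00198 L mol⁻¹ s⁻¹)
    intermediate ⇌ target (K2 = 0.55, k2 = 8.88 × 10⁻⁵ s⁻¹)
    intermediate ⇌ isomer of the product (K3 = 2.7, k3 = 3.14 × 10⁻⁵ s⁻¹)
    target → over-reaction product (k4 = 1.92 × 10⁻⁶ s⁻¹)

| setting | epsilon | zeta | delta |
|---|---|---|---|
| starting material | 0.030 M | 0.10 M | 0.30 M |
| partner | 0.0800 M | 0.0800 M | 0.0800 M |
| time | 30 h | 30 h | 30 h |

1. [target] at the end for epsilon, zeta, delta, in this order
2. how that number moves from the first to the last of them (rises, then falls / rises all the way / falls, then rises / falls all the way / hardly changes)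

- "hardly changes" means that all values lie within two and a half points (for a concentration: within two and a half percent of the largest)
- run time (epsilon): 30 h

- We begin with the supply. Each starting material and partner that react give one intermediate, so the smaller charge, the limiting reagent, caps the pool of intermediate, target, isomer of the product and over-reaction product. That cap is 0.030 M in epsilon and 0.0800 M in zeta and delta.
- Next comes the state that the two reversible steps approach. Balance in the two reversible steps means c(target) = K2 c(intermediate) and c(isomer of the product) = K3 c(intermediate). This gives the resting share, the fraction of intermediate, target and isomer of the product together that stands as target under thermodynamic control among those three, K2/(1+K2+K3) = 12.9%. Multiplied by the caps, it gives 0.00387 M in epsilon and 0.0103 M in zeta and delta.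
- The weak link is the assumption of balance, so we test it. Target and intermediate relax with a half-life of 0.769 h, shorter than the 6.04 h of that pair's exchange with the isomer of the product, so we treat them as one pair.
- Balance within the pair puts 35.5% of the pool on target. As an estimate, we take the feed as instant and start from that balance; then 3.19% of the excess over the resting share remains after 30 h, which adds 0.720% of the pool.
- The pool also leaks to over-reaction product, by about 2.68% at the resting share. Together these corrections give 13.3% of the pool as target: 0.00399 M in epsilon and 0.0106 M in zeta and delta.
- Zeta and delta stand level in that number, so the sign of their difference must come from the feed. Delta's partner has a half-life of 0.324 h, while zeta's late pseudo-first-order tail has 4.86 h. Zeta's pool is therefore younger and keeps slightly more excess, so we commit to a row that rises, then falls a little.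
- The forecast gave 0.0041 M, 0.011 M and 0.0107 M, rises, then falls, with zeta above delta since “its near-equimolar feed arrives late”, whereas our number holds those two level.
- The simulation gives 0.00400 M, 0.0108 M and 0.0105 M, rises, then falls, with the turn at 0.094 M of starting material.
- In epsilon at 1.36 h, target falls back 84 times as fast as it goes on, and its half-life on the onward path, 100 h, is longer than the run of 30 h. At the end, epsilon holds 13.3% of its charge as target against the resting share of 12.9%, and zeta, where the resting share on the partner's charge gives 0.0103 M, holds 0.0108 M.

The constants used here belong to no real substance; the rest is arithmetic.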